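Divide target by starting material in each reading of the amber flask and watch where the quotient stops.

| setting | amber | teal | flask |
|---|---|---|---|
| starting material | 0.075 M | 0.15 M | 0.075 M |
| protic impurity | 0.015 M | 0.015 M | 0.0150 M |
| temperature | 0 °C | −5 °C | 0 °C |
| remark | the very flask that is asked about, followed so far | run made earlier |  |
| time |  |  | 8.0 h |

amber run (percent of the starting material charged)

| time / h | target / % | starting material / % |
|---|---|---|
| 0.500 | 16.5 | 29.5 |
| 1.33 | 19.4 | 23.6 |
| 3.00 | 18.1 | 19.9 |
| 6.00 | 15.1 | 16.6 |

teal run (percent of the starting material charged)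

| time / min | target / % | starting material / % |
|---|---|---|
| 8.00 | 5.5 | 72.2 |
| 20.0 | 9.6 | 49.4 |
| 40.0 | 13.8 | 34.1 |
| 90.0 | 16.3 | 25.7 |

(each reading ± 0.5 percentage points)

- target that was removed still counts
- reactions considered so far: starting material <-> target; starting material <-> isomer of the product A; starting material <-> isomer of the product B; starting material + protic impurity -> quenched substrate; target <-> isomer of the product C
- additions bring no volume worth counting

- elm: at 8.0 h add starting material, 50.0 % of the amount charged, then wait 2.5 h
- maple: at 8.0 h take out 90 % of the target then present, then wait 2.5 h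
- oak: at 8.0 h raise the temperature by 20 K, then wait 2.5 h
- cedar: change nothing and wait 2.5 h more

1. target, in percent of the starting material first charged, at 8.0 h
2. what to do for the largest gain in target; "none" if nothing gains more than 2 percentage points (elm / maple / oak / cedar / none)
3. target present, with what was taken out counted in, in percent of the starting material first charged, after oak
4. target present, with what was taken out counted in, in percent of the starting material first charged, after cedar

In the amber flask the quotient climbs from 0.559 at 0.500 h to 0.910 at 3.00 h and reads the same at 6.00 h. Two species joined by a reversible step keep a steady quotient while that step relaxes much faster than the pair is drained, a quasi-equilibrium. The value read here is 0.910: this plateau ratio, c(target)/c(starting material) once the quotient has stopped climbing, carries the scatter of its two readings, each 0.5 percentage points.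

Frozen at that value, the pair counts as one pool, with target holding a share of 0.476. The amber pool falls from 38.0 % at 3.00 h to 31.7 % at 6.00 h, which, taken as first-order, is a drain of 0.0604 h⁻¹. Carried forward, this reckoning gives 13.4 % of target at 8.0 h and 11.5 % after cedar. It gives nothing for oak: the teal quotient at −5 °C is still climbing at its last readings, from 0.405 at 40.0 min to 0.634 at 90.0 min, so the teal run shows no plateau to read.

The forecast gives 13.5 % at 8.0 h, 12 % after cedar, a figure above this reckoning's, and 7 % after oak, which it calls “very uncertain because the equilibrium's temperature dependence is unknown”. It chooses elm.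

The amber flask holds 14.6 % at 8.0 h, cedar gives 13.6 %, and the best move is oak, reaching 32.2 %, a gain of 18 points that exceeds maple's 9.6 points and elm's 8.7 points.

    starting material ⇌ target (K = 1.10, k = 2.90 × 10⁻⁴ s⁻¹, Ea = 90.0 kJ mol⁻¹, ΔH = 27.0 kJ mol⁻¹)
    starting material ⇌ isomer of the product A (K = 1.60, k = 1.70 × 10⁻⁵ s⁻¹, Ea = 82.0 kJ mol⁻¹, ΔH = −38.0 kJ mol⁻¹)
    starting material ⇌ isomer of the product B (K = 1.70, k = 9.80 × 10⁻⁴ s⁻¹, Ea = 71.0 kJ mol⁻¹, ΔH = −19.0 kJ mol⁻¹)
    starting material + protic impurity → quenched substrate (k = 0.00120 M⁻¹ s⁻¹, Ea = 72.0 kJ mol⁻¹)
    target ⇌ isomer of the product C (K = 2.80, k = 1.00 × 10⁻⁴ s⁻¹, Ea = 92.0 kJ mol⁻¹, ΔH = −50.0 kJ mol⁻¹)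
    (constants at 0 °C)

Put to a neighbour flask kept at 15 °C, the plateau ratio of 0.910 turns its 12.5 % of starting material at 8.00 h into 11.4 % of target, and that flask holds more, 25.6 %.

(All runs stem from a simulated flask with made-up constants, and the scatter is random.)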